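**Two flasks.** A small charge of catalyst, 1.1 mM, works on 0.070 M of starting material and 0.0350 M of reagent to give target. Amber receives the starting material at once, grey over 3.0 d.

| setting | south-west | north-west | south | amber | grey |
|---|---|---|---|---|---|
| starting material | 0.070 M (fed, over 3.0 d) | 0.070 M (fed, over 3.0 d) | 0.14 M (fed, over 3.0 d) | 0.070 M | 0.070 M (fed, over 3.0 d) |
| reagent | 0.035 M | 0.035 M | 0.035 M | 0.0350 M | 0.0350 M |
| catalyst | 1.1 mM | 1.1 mM | 1.1 mM | 1.1 mM | 1.1 mM |
| added ligand | 7 mM | 11 mM | 5 mM | 5.0 mM | 5.0 mM |
| temperature | 75 °C | 86 °C | 75 °C | 80 °C | 80 °C |
| remark | run made earlier | run made earlier | run made earlier | everything together at the start |  |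
| time |  |  |  | 3.0 d | 3.0 d |

- south-west (time / d: target / %): 0.333: 8.0; 0.625: 11.7; 1.04: 14.8; 1.25: 14.5; 1.67: 14.7; 2.08: 13.6; 2.50: 12.7
- north-west (time / d: target / %): 0.125: 3.0; 0.333: 4.8; 0.625: 4.7; 1.04: 2.1; 1.67: 1.0; 2.08: 1.2; 2.50: 0.3
- south (time / d: target / %): 0.500: 8.3; 1.04: 11.9; 1.25: 11.1; 2.08: 10.7; 2.50: 10.8

(readings scatter by 0.5 percentage points)

- which of the two ends with the higher amount of target, in percent of the starting material charged ("neither" if they lie within 2 percentage points) (amber / grey / neither)
- target at the end, in percent of the starting material charged, amber
- target at the end, in percent of the starting material charged, grey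

- the analysis behind the earlier runs scatters by 0.5 percentage points, standard deviation
- percentages count the whole charge, also what has not yet gone in

**Start rate.** The south-west run opens at 0.240 d⁻¹ as a fraction of the charge, read from its first point. Over the next two intervals the rate falls to 0.127 d⁻¹, a factor 1.89, and then to 0.0747 d⁻¹, a further 1.70. Target then reads 14.8% and 14.7% while the feed continues.

**Working span.** The accumulated slowing fits one quantity, the working span: highest target reading divided by start rate 0.616 d. The readings give 0.717 d for the south run, with less ligand, and 0.200 d for the hotter north-west run, with more ligand.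

**Own reckoning.** Grey is warmer than south-west but has less ligand, so this reckoning keeps the south-west rate and span. It also keeps the later south-west decline, a factor 0.858, which gives 12.7% for grey. Going from south-west to south raises the start rate in concentration by 1.38, an apparent order of 0.467, though ligand differs between them. Within one span, grey has received 20.5% of its charge, while amber holds it whole, so amber's rate gains 2.09 and its target comes to 26.6%.

**The forecast.** The forecast names amber, with 17% for amber and 7.5% for grey: “Amber has the full charge present during the catalyst's short life”. This reckoning names the same winner but stands higher than the forecast on amber and on grey.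

**The result.** The flask gives amber as the winner, with 24.4% for amber against 11.7% for grey.

    reagent + target → over-reaction product (k = 0.00114 M⁻¹ s⁻¹, Ea = 62.0 kJ mol⁻¹)
    catalyst + added ligand ⇌ idle complex (K = 15000 M⁻¹, k = 0.00315 M⁻¹ s⁻¹, Ea = 87.0 kJ mol⁻¹, ΔH = −48.0 kJ mol⁻¹)
    starting material + reagent + catalyst → target + catalyst, rate k3*[starting material]*[reagent]*[catalyst]/(1 + ([starting material]/sat3)) (0.999 mM, k = 46.7 M⁻² s⁻¹, Ea = 43.0 kJ mol⁻¹)
    (constants at 80 °C)

Grey ends with 18.8% of over-reaction product, amber with 12.8%. Grey's target divided by the south-west start rate gives a span of 0.487 d, shorter than the south-west reading. The neighbour of grey charged with 6.6 × 10⁻⁴ M of catalyst ends at 6.98%, and with the start rate taken in proportion to catalyst its span comes to 0.484 d.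

The readings come from a simulation from invented constants, noise included.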